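**Retrosynthetic overview**
1. The target is 3,5,7,8,2'-pentamethoxyflavone. Rings A and B are bought intact; only the γ-pyrone ring C is built, and it is closed last.
2. O1–C2: acid cyclodehydration of an o-hydroxyaryl 1,3-diketone whose central carbon already carries the 3-OMe, so no late C-3 oxidation or methylation is needed.
3. C2–C3: Baker–Venkataraman aroyl shift within the 2-methoxybenzoate of 2-hydroxy-ω,3,4,6-tetramethoxyacetophenone.
4. C4–C4a: Friedel–Crafts methoxyacetylation of symmetric 1,2,3,5-tetramethoxybenzene, with ortho-demethylation in the same pot to free the phenol that becomes O1.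

Assumption: the target has no stereocentre and no hindered axis, so it is achiral, "single enantiomer" does not apply, and no stereocontrol is needed.

**Step 1**
Reactants: 1 1,2,3,5-tetramethoxybenzene; 2 methoxyacetyl chloride
Product: 4 1-(2-hydroxy-3,4,6-trimethoxyphenyl)-2-methoxyethan-1-one, via 2,3,4,6,ω-pentamethoxyacetophenone 3 (not isolated)
Conditions: AlCl3 (3 equiv), Et2O, 0 °C → rt, 24 h; ice/2 M HCl
Reagents that add atoms: methoxyacetyl chloride (2), COCC(=O)Cl
Why: Friedel–Crafts acylation can only hit the two symmetry-equivalent, strongly activated ring CH positions of 1, and excess AlCl3 then carries out a chelation-directed ortho-demethylation of 3 at the carbonyl-flanking OMe that is buttressed by the 3-OMe (twisted out of plane, most Lewis basic), while ether-moderated AlCl3 at low temperature keeps acylation ahead of decarbonylation of the acyl chloride; no stereocentre is formed.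

**Step 2**
Reactants: 4 1-(2-hydroxy-3,4,6-trimethoxyphenyl)-2-methoxyethan-1-one; 5 2-methoxybenzoyl chloride
Product: 6 2,3,5-trimethoxy-6-(2-methoxyacetyl)phenyl 2-methoxybenzoate
Conditions: Et3N (1.5 equiv), DMAP (10 mol %), CH2Cl2, 0 °C → rt
Reagents that add atoms: 2-methoxybenzoyl chloride (5), COc1ccccc1C(=O)Cl
Why: DMAP-catalysed O-acylation (nucleophilic catalysis) overcomes the hydrogen-bonded, flanked phenol, which is the only acylable site under these non-enolising conditions; no stereocentre is formed.

**Step 3**
Reactants: 6 2,3,5-trimethoxy-6-(2-methoxyacetyl)phenyl 2-methoxybenzoate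
Product: 8 3,5,7,8-tetramethoxy-2-(2-methoxyphenyl)-4H-chromen-4-one (3,5,7,8,2'-pentamethoxyflavone; target), via α-methoxy-1,3-diketone 7 (not isolated)
Conditions: KOt-Bu (2.2 equiv), THF, 0 °C → rt; then AcOH, conc. H2SO4 (3 equiv), THF distilled off, 90 °C, 1 h
Reagents that add atoms: none
Why: Baker–Venkataraman rearrangement (intramolecular Claisen-type O→C aroyl transfer from the α-methoxy ketone enolate) gives 7, whose phenol adds to the aroyl carbonyl and loses water under acid catalysis (cyclodehydration) to form the aromatic γ-pyrone, the aryl methyl ethers surviving brief hot AcOH/H2SO4 and the labile CH(OMe) centre of 7 vanishing in the planar, achiral product.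

**Compound list**
1 | 1,2,3,5-tetramethoxybenzene | COc1cc(OC)c(OC)c(OC)c1 | starting material
2 | methoxyacetyl chloride | COCC(=O)Cl | starting material
3 | 2-methoxy-1-(2,3,4,6-tetramethoxyphenyl)ethan-1-one (2,3,4,6,ω-pentamethoxyacetophenone) | COCC(=O)c1c(OC)cc(OC)c(OC)c1OC | intermediate
4 | 1-(2-hydroxy-3,4,6-trimethoxyphenyl)-2-methoxyethan-1-one | COCC(=O)c1c(O)c(OC)c(OC)cc1OC | intermediate
5 | 2-methoxybenzoyl chloride | COc1ccccc1C(=O)Cl | starting material
6 | 2,3,5-trimethoxy-6-(2-methoxyacetyl)phenyl 2-methoxybenzoate | COCC(=O)c1c(OC)cc(OC)c(OC)c1OC(=O)c1ccccc1OC | intermediate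
7 | 1-(2-hydroxy-3,4,6-trimethoxyphenyl)-2-methoxy-3-(2-methoxyphenyl)propane-1,3-dione (racemic, enolisable centre) | COc1ccccc1C(=O)C(OC)C(=O)c1c(O)c(OC)c(OC)cc1OC | intermediate
8 | 3,5,7,8-tetramethoxy-2-(2-methoxyphenyl)-4H-chromen-4-one (3,5,7,8,2'-pentamethoxyflavone) | COc1ccccc1-c1oc2c(OC)c(OC)cc(OC)c2c(=O)c1OC | target

**Total step count:** 3. **Longest linear sequence:** 3 (1 → 4 → 6 → 8).

**Steps most likely to fail, in order of risk**

Step 1 is the most at risk. The methoxyacetyl chloride–AlCl3 complex can lose CO to give a methoxymethyl cation, which leads to chloromethylation or diarylmethanes. The ether cleavage could also occur at the 6-OMe or go twice. The regiochemistry of 4 is checked by NOE: H-5 must see two OMe groups.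

The fallback sets out from 1 and comes back at 4, passing through 3, which is now isolated. Directed ortho-lithiation of 1 (n-BuLi, TMEDA, THF, 0 °C) at the CH flanked by two OMe groups gives (2,3,4,6-tetramethoxyphenyl)lithium F1. This is acylated with N,2-dimethoxy-N-methylacetamide (Weinreb ketone synthesis, −78 → 0 °C, dilute HCl quench) to give 3 without any acylium ion. A separate chelation-controlled mono-demethylation with BCl3 (1.1 equiv, CH2Cl2, −78 → 0 °C) then gives 4.

Step 3 is second. tert-Butoxide may cleave the aryl ester back to 4 or trigger a retro-Claisen of the crowded diketone. Enolisation of the twisted di-ortho-substituted ketone may be slow, and the acid stage could nick the 5-OMe.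

The fallback sets out from 4 and comes back at 8. It replaces acyl transfer by an aldol and oxidation logic. Claisen–Schmidt condensation of 4 with 2-methoxybenzaldehyde (KOH, EtOH, rt) gives (Z)-1-(2-hydroxy-3,4,6-trimethoxyphenyl)-2-methoxy-3-(2-methoxyphenyl)prop-2-en-1-one F2. In I2 (10 mol %)/DMSO at 120–130 °C this closes by oxa-Michael addition to rac-trans-3,5,7,8-tetramethoxy-2-(2-methoxyphenyl)chroman-4-one F3. F3 is dehydrogenated in the same pot to 8, which erases both transient stereocentres.

Step 2 is third. The phenol of 4 is flanked on both sides and strongly hydrogen bonded, so O-acylation may stall or give mixtures.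

The fallback sets out from 4 and comes back at 7, skipping the ester. LiHMDS (3.3 equiv, THF, −78 °C) converts 4 into dilithium 2-[(Z)-2-methoxy-1-oxidoethenyl]-3,5,6-trimethoxyphenolate F4. Its enolate carbon is aroylated directly by 5 (−78 °C → rt, HCl quench) to give 7. This is then cyclodehydrated with AcOH/H2SO4 as in the second half of step 3.

**Further compounds**
F1 | step 1 | (2,3,4,6-tetramethoxyphenyl)lithium | [Li]c1c(OC)cc(OC)c(OC)c1OC
F2 | step 3 | (Z)-1-(2-hydroxy-3,4,6-trimethoxyphenyl)-2-methoxy-3-(2-methoxyphenyl)prop-2-en-1-one | CO/C(=C\c1ccccc1OC)C(=O)c1c(O)c(OC)c(OC)cc1OC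
F3 | step 3 | rac-trans-3,5,7,8-tetramethoxy-2-(2-methoxyphenyl)chroman-4-one (one enantiomer drawn) | COc1ccccc1[C@@H]1[C@H](C(=O)c2c(OC)cc(OC)c(OC)c2O1)OC
F4 | step 2 | dilithium 2-[(Z)-2-methoxy-1-oxidoethenyl]-3,5,6-trimethoxyphenolate | CO/C=C(\[O-])c1c([O-])c(OC)c(OC)cc1OC.[Li+].[Li+]
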